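**Assumption:** the SMILES is read at face value as the (2S,3R,4R) isomer (2‑methyl and the C4 acetate arm cis, 3‑formyl trans to both). Its C4 centre is the mirror image of the corresponding (S) centre of oleuropein, so that centre is built by asymmetric catalysis; the sodium salt of methyl formylacetate (6) is taken as a catalogue reagent.

## Retrosynthetic overview

1. Target 11 ⇐ open‑chain enol 10 by 6‑endo oxa‑Michael addition of the formyl‑ester enol to the (E)‑ethylidene enal, as a secoiridoid aglycone closes after loss of glucose; this forms the only ring of the target, last, and sets C2 and C3 from C4.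
2. 10 ⇐ enol lactone 8 + hydroxytyrosol 9: one acyl transfer installs the ester and unmasks the enol.
3. 8 ⇐ dienal acid 5 + formylacetate 6 by enantioselective Michael addition–lactonisation; this sets C4 and forms a temporary dihydropyranone ring, first.
4. 5 ⇐ (Z)‑2‑bromobut‑2‑enal 3 + acrylic acid 4 (Heck); 3 ⇐ crotonaldehyde 1.

## Route

Step 1
Reactants: 1 (E)-but-2-enal (crotonaldehyde)
Product: 3 (2Z)-2-bromobut-2-enal, via 2,3-dibromobutanal 2 (not isolated)
Conditions: Br2 (1.0 equiv), CH2Cl2, −20 °C; then Et3N (1.2 equiv), 0 °C to rt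
Reagents that add atoms: bromine, BrBr
Why: Bromination–dehydrobromination: anti addition of Br2 to the enal, then base removes the acidic α‑hydrogen and the β‑bromide leaves, giving the more stable Z α‑bromoenal (CHO trans to CH3); no stereocentre is kept.

Step 2
Reactants: 3 (2Z)-2-bromobut-2-enal; 4 acrylic acid
Product: 5 (2E,4E)-4-formylhexa-2,4-dienoic acid
Conditions: Pd(OAc)2 (5 mol%), P(o-tol)3 (10 mol%), NaOAc (2.5 equiv), DMF, 60 °C; dilute HCl work-up
Reagents that add atoms: none
Why: Mizoroki–Heck reaction: zerovalent palladium inserts into the vinyl C–Br bond with retention of geometry, and syn carbopalladation of acrylate followed by syn β‑hydride elimination gives the (2E)‑enoic acid; no stereocentre is formed.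

Step 3
Reactants: 5 (2E,4E)-4-formylhexa-2,4-dienoic acid; 6 sodium (E)-3-methoxy-3-oxoprop-1-en-1-olate (sodium salt of methyl formylacetate)
Product: 8 methyl (4R)-4-[(2E)-1-oxobut-2-en-2-yl]-2-oxo-3,4-dihydro-2H-pyran-5-carboxylate, via mixed pivalic anhydride 7 (not isolated)
Conditions: t-BuCOCl (1.05 equiv), i-Pr2NEt (1.1 equiv), THF, 0 °C, 30 min; then 6 (1.3 equiv), (2S,3R)-HyperBTM [(2S,3R)-3-isopropyl-2-phenyl-3,4-dihydro-2H-benzo[4,5]thiazolo[3,2-a]pyrimidine] (10 mol%), 15-crown-5 (10 mol%), −40 °C to 0 °C
Reagents that add atoms: none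
Why: Proposed new method: the isothiourea is acylated at the less hindered carbonyl of 7 to give an s‑cis α,β‑unsaturated acyl ammonium ion held planar by an S···O contact; enolate 6 adds through carbon to the β‑carbon on the face opposite the catalyst's pseudo‑axial phenyl group, which by this model sets C4 as R (the enantiomeric catalyst is used if the measured sense is opposite), and the enol oxygen then lactonises onto the acyl ammonium and releases the catalyst; the closest known reaction type is the isothiourea‑catalysed Michael addition–lactonisation of α,β‑unsaturated anhydrides with 1,3‑diketones and β‑keto esters, extended here to a formylacetate nucleophile and a formyl‑bearing dienoyl donor, with irreversible six‑membered lactonisation relied on to drain the 1,4‑adduct over reversible addition at the remote enal carbon.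

Step 4
Reactants: 8 methyl (4R)-4-[(2E)-1-oxobut-2-en-2-yl]-2-oxo-3,4-dihydro-2H-pyran-5-carboxylate; 9 2-(3,4-dihydroxyphenyl)ethanol (hydroxytyrosol)
Product: 11 methyl (2S,3R,4R)-4-{2-[2-(3,4-dihydroxyphenyl)ethoxy]-2-oxoethyl}-3-formyl-2-methyl-3,4-dihydro-2H-pyran-5-carboxylate (target), via open-chain enol ester 10 (not isolated)
Conditions: immobilised Candida antarctica lipase B, 4 Å molecular sieves, 2-MeTHF, 35 °C, N2; stop at full conversion of 8, filter, rapid chromatography on neutral silica (no base)
Reagents that add atoms: none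
Why: Proposed new method: the lipase serine is acylated by the enol lactone (an enol ester, the classic irreversible acyl donor) and passes the acyl group to the primary alcohol of 9 but not to the phenols, freeing enol 10, whose oxygen adds 6‑endo to the ethylidene enal; closure through a half‑chair with the C4 side chain pseudo‑axial (no allylic strain with the ester) places the new C2 methyl cis to that chain (2S), ketonisation leaves the formyl group trans to both neighbours (3R), and C4 is untouched, so the kinetic product is the target as long as base, acid and heat that would reverse the oxa‑Michael step are avoided; the closest known reaction types are lipase transesterification of hydroxytyrosol with vinyl esters, lipase alcoholysis of 3‑substituted glutaric anhydrides, and the spontaneous ring closure of the open form of a secoiridoid aglycone, used here in the mirror‑image series.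

## Compound list

1 | (E)-but-2-enal (crotonaldehyde) | C/C=C/C=O | starting material
2 | 2,3-dibromobutanal (racemic) | CC(Br)C(Br)C=O | intermediate
3 | (2Z)-2-bromobut-2-enal | C/C=C(\Br)C=O | intermediate
4 | acrylic acid | C=CC(=O)O | starting material
5 | (2E,4E)-4-formylhexa-2,4-dienoic acid | C/C=C(C=O)\C=C\C(=O)O | intermediate
6 | sodium (E)-3-methoxy-3-oxoprop-1-en-1-olate | COC(=O)/C=C/[O-].[Na+] | starting material
7 | (2E,4E)-4-formylhexa-2,4-dienoic pivalic anhydride | C/C=C(C=O)\C=C\C(=O)OC(=O)C(C)(C)C | intermediate
8 | methyl (4R)-4-[(2E)-1-oxobut-2-en-2-yl]-2-oxo-3,4-dihydro-2H-pyran-5-carboxylate | COC(=O)C1=COC(=O)C[C@@H]1/C(C=O)=C\C | intermediate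
9 | 2-(3,4-dihydroxyphenyl)ethanol (hydroxytyrosol) | OCCc1ccc(O)c(O)c1 | starting material
10 | 5-[2-(3,4-dihydroxyphenyl)ethyl] 1-methyl (2E,3R)-2-(hydroxymethylidene)-3-[(2E)-1-oxobut-2-en-2-yl]pentanedioate | COC(=O)/C(=C/O)[C@H](CC(=O)OCCc1ccc(O)c(O)c1)/C(C=O)=C\C | intermediate
11 | methyl (2S,3R,4R)-4-{2-[2-(3,4-dihydroxyphenyl)ethoxy]-2-oxoethyl}-3-formyl-2-methyl-3,4-dihydro-2H-pyran-5-carboxylate | COC(=O)C1=CO[C@@H](C)[C@H](C=O)[C@H]1CC(=O)OCCc1ccc(O)c(O)c1 | target

## Step count and risks

Total steps: 4. Longest linear sequence: 4 (1 → 3 → 5 → 8 → 11).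

**Most likely to fail, first: step 3.** The soft enolate may add at the remote ethylidene carbon, which the free aldehyde also activates; the two aldehydes may undergo aldol chemistry; and selectivity with a formylacetate is untested. The fallback sets out from 5 and masks the aldehyde. HC(OMe)3, MeOH and cat. pyridinium p‑toluenesulfonate at rt give (2E,4E)-4-(dimethoxymethyl)hexa-2,4-dienoic acid F2. Its mixed pivalic anhydride F3 (t‑BuCOCl, i‑Pr2NEt, THF, 0 °C) is annulated with 6 under the same isothiourea catalysis to methyl (4R)-4-[(2E)-1,1-dimethoxybut-2-en-2-yl]-2-oxo-3,4-dihydro-2H-pyran-5-carboxylate F4, in which the remote alkene carbon is no longer an enal β‑carbon. Brief treatment with wet acetone and cat. pyridinium p‑toluenesulfonate at rt unmasks the aldehyde, and the route is rejoined at 8.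

**Second: step 4.** The lipase may not accept the bulky β‑branched lactone, and the diastereomer ratio rests on kinetic closure. The fallback sets out from 8 and separates ring closure from esterification. Water in THF with cat. 4‑(dimethylamino)pyridine at rt opens the lactone to (3R,4E)-4-(hydroxymethylidene)-5-methoxy-5-oxo-3-[(2E)-1-oxobut-2-en-2-yl]pentanoic acid F5. F5 closes by the same oxa‑Michael addition to 2-[(2S,3R,4R)-3-formyl-5-(methoxycarbonyl)-2-methyl-3,4-dihydro-2H-pyran-4-yl]acetic acid F6. A Mitsunobu esterification of F6 with 9 (PPh3, diisopropyl azodicarboxylate, THF, 0 °C) activates only the primary alcohol and lets the carboxylic acid, far more acidic than the phenols, act as the nucleophile; this rejoins the route at 11.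

**Third: step 2.** The bromoenal and the dienal product are sensitive to base and heat under Heck conditions. The fallback sets out from 3 and uses a room‑temperature transmetalation coupling with the acid protected. Suzuki–Miyaura coupling with tert‑butyl (E)-3-(4,4,5,5-tetramethyl-1,3,2-dioxaborolan-2-yl)acrylate (Pd(PPh3)4, K3PO4, THF/H2O, 40 °C) gives tert‑butyl (2E,4E)-4-formylhexa-2,4-dienoate F1. CF3CO2H in CH2Cl2 at 0 °C cleaves the ester, and the route is rejoined at 5.

## Further compounds

F1 | step 2 | tert-butyl (2E,4E)-4-formylhexa-2,4-dienoate | C/C=C(C=O)\C=C\C(=O)OC(C)(C)C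
F2 | step 3 | (2E,4E)-4-(dimethoxymethyl)hexa-2,4-dienoic acid | C/C=C(C(OC)OC)\C=C\C(=O)O
F3 | step 3 | (2E,4E)-4-(dimethoxymethyl)hexa-2,4-dienoic pivalic anhydride | C/C=C(C(OC)OC)\C=C\C(=O)OC(=O)C(C)(C)C
F4 | step 3 | methyl (4R)-4-[(2E)-1,1-dimethoxybut-2-en-2-yl]-2-oxo-3,4-dihydro-2H-pyran-5-carboxylate | COC(=O)C1=COC(=O)C[C@@H]1/C(C(OC)OC)=C\C
F5 | step 4 | (3R,4E)-4-(hydroxymethylidene)-5-methoxy-5-oxo-3-[(2E)-1-oxobut-2-en-2-yl]pentanoic acid | COC(=O)/C(=C/O)[C@H](CC(=O)O)/C(C=O)=C\C
F6 | step 4 | 2-[(2S,3R,4R)-3-formyl-5-(methoxycarbonyl)-2-methyl-3,4-dihydro-2H-pyran-4-yl]acetic acid | COC(=O)C1=CO[C@@H](C)[C@H](C=O)[C@H]1CC(=O)O
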